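**Plan**

- Retrosynthesis (isochromene locants C1, O2, C3, C4, C4a, C5–C8, C8a): cut the C7–O bond of the butanoate to reach a 6-hydroxy-5,8-quinone; cut the C3–side-chain bond to reach a 4-methoxyisochroman-3-one; cut C4–C4a to reach a methoxyacetate ester hung from C1 of a ring A p-quinone monoketal.
- Enabling feature: O5 and O8 are para on ring A. Oxidising the C8 phenol of a commercial aldehyde (free para position C5) to the C5 monoketal installs O5 and turns C4a, the position of the arene that electrophiles do not reach, into the β-carbon of the C8 enone. C4, the α-carbon of the ester tethered through O2–C1, is then within reach of it.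
- Forward: ring A is bought; the pyran ring closes by C4–C4a (step 5) with re-aromatisation; the side chain is joined to C3 through the lactone-derived ketene acetal phosphate; ring A is raised to the 5,8-quinone and acyloxylated at C7; a C1–H to O5 tautomerisation gives the chromophore.
- Stereochemistry: the only stereocentre, C7 (S), is set in step 11 by a C2-symmetric chiral aryl iodane that transfers butanoate to one face of the C6 enol. The C4 centre made in step 5 is racemic and is erased in step 7.

Key step: step 5

Assumption: the target is taken in the drawn tautomeric form (C5 enol, C6 and C8 ketones), expected to be the stable form of the C5/C6 dione because O2–C1=C8a–C8=O is then a vinylogous ester.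
Assumption: the sense of induction of the chiral iodane cannot be predicted with certainty; the iodoarene enantiomer that gives the (7S)-product in a test run is used.

**Step 1**
Reactants: 1 2,4-dihydroxy-3-methylbenzaldehyde
Product: 2 4-(allyloxy)-2-hydroxy-3-methylbenzaldehyde
Conditions: allyl bromide (1.1 equiv), K2CO3 (1.1 equiv), acetone, reflux
Reagents that add atoms: allyl bromide, C=CCBr
Why: Williamson etherification; the 4-OH is the more acidic, non-chelated phenol, whereas the 2-OH is held in a hydrogen bond to the aldehyde, so monoalkylation at O4 (the later O6) is expected.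

**Step 2**
Reactants: 2 4-(allyloxy)-2-hydroxy-3-methylbenzaldehyde
Product: 3 3-(allyloxy)-6-(hydroxymethyl)-2-methylphenol
Conditions: NaBH4, MeOH, 0 °C
Reagents that add atoms: none
Why: Hydride reduction of the aldehyde gives the salicyl alcohol that carries C1 at the oxidation level needed for the tether; the allyl ether is inert.

**Step 3**
Reactants: 3 3-(allyloxy)-6-(hydroxymethyl)-2-methylphenol
Product: 5 3-(allyloxy)-6-(hydroxymethyl)-4,4-dimethoxy-2-methylcyclohexa-2,5-dien-1-one, via monomethoxy phenol 4 (not isolated)
Conditions: PhI(OAc)2 (2.2 equiv), MeOH, 0 °C to rt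
Reagents that add atoms: methanol, CO
Why: Oxidative dearomatisation of a para-unsubstituted phenol with PhI(OAc)2 in methanol: the first equivalent introduces methoxy para to the phenol (the future O5), the second converts the resulting 4-methoxyphenol into the p-quinone monoketal.

**Step 4**
Reactants: 5 3-(allyloxy)-6-(hydroxymethyl)-4,4-dimethoxy-2-methylcyclohexa-2,5-dien-1-one; 6 methoxyacetyl chloride
Product: 7 [4-(allyloxy)-3,3-dimethoxy-5-methyl-6-oxocyclohexa-1,4-dien-1-yl]methyl methoxyacetate
Conditions: pyridine, DMAP (cat.), CH2Cl2, 0 °C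
Reagents that add atoms: none
Why: Acylation of the only hydroxyl group by an acid chloride (nucleophilic catalysis) ties the C3–C4 unit, with its methoxy group, to C1 through O2.

**Step 5**
Reactants: 7 [4-(allyloxy)-3,3-dimethoxy-5-methyl-6-oxocyclohexa-1,4-dien-1-yl]methyl methoxyacetate
Product: 10 6-(allyloxy)-8-hydroxy-4,5-dimethoxy-7-methylisochroman-3-one (racemic at C4), via potassium ester enolate 8 (not isolated), via conjugate-adduct potassium dienolate 9 (not isolated)
Conditions: KN(SiMe3)2 (1.1 equiv), 18-crown-6, THF, −78 to 0 °C; then MeSO3H (1.2 equiv), 0 °C to rt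
Reagents that add atoms: none
Why: KN(SiMe3)2 converts the methoxyacetate into potassium enolate 8, whose α-carbon (the future C4) adds in conjugate fashion to C4a, the β-carbon of the C8 enone of the quinone monoketal, to give dienolate 9; acid then ionises the C5 ketal, methanol is lost across C4a–C5 and tautomerisation of the C8 ketone restores the arene, so that a carbon nucleophile is joined to a ring position that electrophiles cannot reach in the phenol (polarity reversal of ring A through its oxidation level). The closest known reaction type is the Michael addition of enolates and other stabilised carbanions to p-quinone monoketals followed by aromatising loss of methanol, as in the Hauser–Kraus annulation. The pyran ring closes as its lactone in a 6-endo-trig mode, the C4a=C8a double bond lying inside the new six-membered ring. The C4 stereocentre formed here is not controlled and need not be, since it becomes sp2 in step 7. The selectivity needed is 1,4- over 1,2-addition (attack on the C8 carbonyl would also close a six-membered ring): the aldolate can revert under the potassium/crown-ether conditions whereas only the conjugate adduct is drained by aromatisation, and the other enone β-carbon (C6) is out of reach of the tether and deactivated by its alkoxy group. Loss of the benzylic carboxylate from dienolate 9 is reversible, and the quinone methide acid so formed would re-close to the same lactone.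

**Step 6**
Reactants: 10 6-(allyloxy)-8-hydroxy-4,5-dimethoxy-7-methylisochroman-3-one
Product: 11 6,8-bis(allyloxy)-4,5-dimethoxy-7-methylisochroman-3-one (racemic at C4)
Conditions: allyl bromide (1.5 equiv), K2CO3, acetone, 50 °C
Reagents that add atoms: allyl bromide, C=CCBr
Why: Williamson etherification masks the C8 phenol for the enolate chemistry of steps 7 and 8; K2CO3 is too weak a base to deprotonate C4 of the lactone.

**Step 7**
Reactants: 11 6,8-bis(allyloxy)-4,5-dimethoxy-7-methylisochroman-3-one
Product: 13 6,8-bis(allyloxy)-4,5-dimethoxy-7-methyl-1H-isochromen-3-yl diphenyl phosphate, via potassium lactone enolate 12 (not isolated)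
Conditions: KN(SiMe3)2 (1.2 equiv), THF/DMPU, −78 °C; then ClP(O)(OPh)2 (1.3 equiv), −78 to 0 °C
Reagents that add atoms: diphenyl chlorophosphate, O=P(Cl)(Oc1ccccc1)Oc1ccccc1
Why: O-Phosphorylation of the arene-conjugated lactone enolate by the hard phosphoryl chloride gives the ketene acetal phosphate, a standard lactone-derived cross-coupling partner, and erases the racemic C4 centre.

**Step 8**
Reactants: 13 6,8-bis(allyloxy)-4,5-dimethoxy-7-methyl-1H-isochromen-3-yl diphenyl phosphate; 14 tert-butyl(dimethyl)(prop-2-en-1-yloxy)silane
Product: 16 6,8-bis(allyloxy)-3-[3-(tert-butyldimethylsilyloxy)propyl]-4,5-dimethoxy-7-methyl-1H-isochromene, via alkylborane 15 (not isolated)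
Conditions: 14 (1.5 equiv), 9-BBN dimer (1.4 equiv of B–H), THF, 0 °C to rt; then 13, PdCl2(dppf) (10 mol %), aq. Cs2CO3, DMF, rt to 50 °C
Reagents that add atoms: none
Why: B-alkyl Suzuki–Miyaura coupling: anti-Markovnikov hydroboration of 14 gives primary alkylborane 15, which couples with the ketene acetal phosphate to give the C3-alkyl enol ether; no free 9-BBN is left to attack the aryl allyl ethers, which are also inert to the palladium catalyst in the absence of a soft nucleophile.

**Step 9**
Reactants: 16 6,8-bis(allyloxy)-3-[3-(tert-butyldimethylsilyloxy)propyl]-4,5-dimethoxy-7-methyl-1H-isochromene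
Product: 17 3-[3-(tert-butyldimethylsilyloxy)propyl]-4,5-dimethoxy-7-methyl-1H-isochromene-6,8-diol
Conditions: Pd(PPh3)4 (5 mol %), morpholine (6 equiv), THF, rt, argon
Reagents that add atoms: none
Why: Allyl transfer of the Tsuji–Trost type, catalysed by zerovalent palladium, from both aryl allyl ethers to morpholine frees O6 and O8 under non-acidic conditions that spare the enol ether and the silyl ether.

**Step 10**
Reactants: 17 3-[3-(tert-butyldimethylsilyloxy)propyl]-4,5-dimethoxy-7-methyl-1H-isochromene-6,8-diol
Product: 18 3-[3-(tert-butyldimethylsilyloxy)propyl]-6-hydroxy-4-methoxy-7-methyl-1H-isochromene-5,8-dione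
Conditions: PhI(OAc)2 (1.0 equiv), MeCN/pH 7 phosphate buffer, 0 °C
Reagents that add atoms: water, O
Why: Oxidative demethylation of a 4-methoxyphenol by PhI(OAc)2 in aqueous acetonitrile (ipso attack of water at C5, loss of methanol) gives the 5,8-quinone fused to the 1H-pyran, in which the C6 hydroxyl is now the enol of a cyclic 2-methyl-1,3-dicarbonyl.

**Step 11**
Reactants: 18 3-[3-(tert-butyldimethylsilyloxy)propyl]-6-hydroxy-4-methoxy-7-methyl-1H-isochromene-5,8-dione
Product: 20 (7S)-3-[3-(tert-butyldimethylsilyloxy)propyl]-5-hydroxy-4-methoxy-7-methyl-6,8-dioxo-7,8-dihydro-6H-isochromen-7-yl butanoate, via ene-trione butanoate 19 (not isolated)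
Conditions: C2-symmetric 2-iodo-1,3-bis[1-(mesitylcarbamoyl)ethoxy]benzene (1.2 equiv, enantiomer chosen for the 7S configuration), mCPBA (1.1 equiv), butyric acid (10 equiv), CH2Cl2, rt, 1 h; then 18, −40 to −10 °C; then NEt3 (0.1 equiv), 0 °C
Reagents that add atoms: butyric acid, CCCC(O)=O
Why: Proposed new method: the acidic C6 enol of the hydroxyquinone should exchange for a butanoate ligand on the trivalent iodine centre formed in the flask, after which butanoate is delivered to C7 with loss of the iodoarene, the lactamide arms of the C2-symmetric reagent shielding one face of the planar enol; the closest known reaction types are the α-acyloxylation of enolised 1,3-dicarbonyls by PhI(OAc)2 and the enantioselective dearomatising oxygenation of phenols and naphthols by lactate-derived chiral aryl iodanes, and ene-trione 19 then tautomerises (C1–H to O5, amine catalysis) to the conjugated 5-hydroxy-6,8-dione.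

**Step 12**
Reactants: 20 (7S)-3-[3-(tert-butyldimethylsilyloxy)propyl]-5-hydroxy-4-methoxy-7-methyl-6,8-dioxo-7,8-dihydro-6H-isochromen-7-yl butanoate
Product: 21 (7S)-5-hydroxy-3-(3-hydroxypropyl)-4-methoxy-7-methyl-6,8-dioxo-7,8-dihydro-6H-isochromen-7-yl butanoate
Conditions: HF·pyridine, pyridine, THF, 0 °C
Reagents that add atoms: none
Why: Fluoride-mediated cleavage of the primary silyl ether under buffered conditions should leave the vinylogous ester, the C5 enol and the tertiary butanoate untouched, and the quaternary C7 centre cannot epimerise.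

**Compound list**

1 | 2,4-dihydroxy-3-methylbenzaldehyde | O=Cc1ccc(O)c(C)c1O | starting material
2 | 4-(allyloxy)-2-hydroxy-3-methylbenzaldehyde | O=Cc1ccc(OCC=C)c(C)c1O | intermediate
3 | 3-(allyloxy)-6-(hydroxymethyl)-2-methylphenol | OCc1ccc(OCC=C)c(C)c1O | intermediate
4 | 3-(allyloxy)-6-(hydroxymethyl)-4-methoxy-2-methylphenol | OCc1cc(OC)c(OCC=C)c(C)c1O | intermediate
5 | 3-(allyloxy)-6-(hydroxymethyl)-4,4-dimethoxy-2-methylcyclohexa-2,5-dien-1-one | O=C1C(CO)=CC(OC)(OC)C(OCC=C)=C1C | intermediate
6 | methoxyacetyl chloride | COCC(Cl)=O | starting material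
7 | [4-(allyloxy)-3,3-dimethoxy-5-methyl-6-oxocyclohexa-1,4-dien-1-yl]methyl methoxyacetate | O=C1C(COC(=O)COC)=CC(OC)(OC)C(OCC=C)=C1C | intermediate
8 | potassium ester enolate of 7 | [K+].[O-]C(=COC)OCC1=CC(OC)(OC)C(OCC=C)=C(C)C1=O | intermediate
9 | potassium 6-(allyloxy)-4,5,5-trimethoxy-7-methyl-3-oxo-3,4,4a,5-tetrahydro-1H-isochromen-8-olate (mixture of diastereomers) | [K+].[O-]C1=C2COC(=O)C(OC)C2C(OC)(OC)C(OCC=C)=C1C | intermediate
10 | 6-(allyloxy)-8-hydroxy-4,5-dimethoxy-7-methylisochroman-3-one (racemic) | COC1C(=O)OCc2c(O)c(C)c(OCC=C)c(OC)c12 | intermediate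
11 | 6,8-bis(allyloxy)-4,5-dimethoxy-7-methylisochroman-3-one (racemic) | COC1C(=O)OCc2c(OCC=C)c(C)c(OCC=C)c(OC)c12 | intermediate
12 | potassium 6,8-bis(allyloxy)-4,5-dimethoxy-7-methyl-1H-isochromen-3-olate | [K+].COC1=C([O-])OCc2c(OCC=C)c(C)c(OCC=C)c(OC)c12 | intermediate
13 | 6,8-bis(allyloxy)-4,5-dimethoxy-7-methyl-1H-isochromen-3-yl diphenyl phosphate | COC1=C(OP(=O)(Oc3ccccc3)Oc3ccccc3)OCc2c(OCC=C)c(C)c(OCC=C)c(OC)c12 | intermediate
14 | tert-butyl(dimethyl)(prop-2-en-1-yloxy)silane | C=CCO[Si](C)(C)C(C)(C)C | starting material
15 | 9-[3-(tert-butyldimethylsilyloxy)propyl]-9-borabicyclo[3.3.1]nonane | CC(C)(C)[Si](C)(C)OCCCB1C2CCCC1CCC2 | intermediate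
16 | 6,8-bis(allyloxy)-3-[3-(tert-butyldimethylsilyloxy)propyl]-4,5-dimethoxy-7-methyl-1H-isochromene | COC1=C(CCCO[Si](C)(C)C(C)(C)C)OCc2c(OCC=C)c(C)c(OCC=C)c(OC)c12 | intermediate
17 | 3-[3-(tert-butyldimethylsilyloxy)propyl]-4,5-dimethoxy-7-methyl-1H-isochromene-6,8-diol | COC1=C(CCCO[Si](C)(C)C(C)(C)C)OCc2c(O)c(C)c(O)c(OC)c12 | intermediate
18 | 3-[3-(tert-butyldimethylsilyloxy)propyl]-6-hydroxy-4-methoxy-7-methyl-1H-isochromene-5,8-dione | COC1=C(CCCO[Si](C)(C)C(C)(C)C)OCC2=C1C(=O)C(O)=C(C)C2=O | intermediate
19 | (7S)-3-[3-(tert-butyldimethylsilyloxy)propyl]-4-methoxy-7-methyl-5,6,8-trioxo-5,6,7,8-tetrahydro-1H-isochromen-7-yl butanoate | CCCC(=O)O[C@@]1(C)C(=O)C2=C(C(OC)=C(CCCO[Si](C)(C)C(C)(C)C)OC2)C(=O)C1=O | intermediate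
20 | (7S)-3-[3-(tert-butyldimethylsilyloxy)propyl]-5-hydroxy-4-methoxy-7-methyl-6,8-dioxo-7,8-dihydro-6H-isochromen-7-yl butanoate | CCCC(=O)O[C@@]1(C)C(=O)C2=COC(CCCO[Si](C)(C)C(C)(C)C)=C(OC)C2=C(O)C1=O | intermediate
21 | (7S)-5-hydroxy-3-(3-hydroxypropyl)-4-methoxy-7-methyl-6,8-dioxo-7,8-dihydro-6H-isochromen-7-yl butanoate | CCCC(=O)O[C@@]1(C)C(=O)C2=COC(CCCO)=C(OC)C2=C(O)C1=O | target

**Step count and risks**

Total step count: 12. Longest linear sequence: 12 steps (1 to 21); 6 and 14 are commercial and enter directly.

Steps most likely to fail: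

1. Step 11 (proposed new method). What may go wrong: poor facial discrimination in the butanoate transfer, scrambling of carboxylate ligands on iodine, or oxidation elsewhere in the electron-rich pyran. The fallback sets out from 18 and comes back at 20. Compound 18 is treated with PhI(OAc)2 in the presence of excess butyric acid (ligand exchange on iodine in the flask), which is the known α-acyloxylation of enolised 1,3-dicarbonyls by diacyloxyiodobenzenes. Tautomerisation with NEt3 should give the racemic 7-butanoate F1. The enantiomers are then separated by preparative chromatography on a chiral stationary phase to give 20.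

2. Step 5 (key step). What may go wrong: kinetic 1,2-addition of the enolate to the C8 carbonyl that fails to revert, or proton transfer and elimination of the benzylic carboxylate outrunning the conjugate addition. The fallback sets out from 5 and comes back at 10, and replaces the simple ester enolate by a soft, doubly stabilised donor of the phthalide-sulfone type. Methoxymethyl phenyl sulfone is lithiated (n-BuLi) and carboxylated with CO2 to give 2-methoxy-2-(phenylsulfonyl)acetic acid F2. This acid is esterified with 5 (DCC, DMAP) to give the sulfonyl ester F3. Cs2CO3 in MeCN followed by MeSO3H should effect conjugate addition and aromatisation to the 4-(phenylsulfonyl) lactone F4. Reductive desulfonylation with SmI2 (THF/MeOH, −78 °C) then gives 10.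

3. Step 3. What may go wrong: the double oxidation stalling at the monomethoxy phenol, attack of methanol at an ortho position, or decomposition of the salicyl alcohol through quinone methide formation. The fallback sets out from 2 and comes back at 5, and introduces O5 before the dearomatisation. Compound 2 is brominated para to the free phenol (NBS, MeCN) to give 4-(allyloxy)-5-bromo-2-hydroxy-3-methylbenzaldehyde F5. Copper-mediated methoxylation (NaOMe, CuBr, DMF/MeOH, 100 °C) gives 4-(allyloxy)-2-hydroxy-5-methoxy-3-methylbenzaldehyde F6. Reduction with NaBH4 gives 4, now isolated, and a single oxidation of this 4-methoxyphenol with PhI(OAc)2 (1.1 equiv) in MeOH gives 5.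

**Further compounds**

F1 | step 11 | racemic 3-[3-(tert-butyldimethylsilyloxy)propyl]-5-hydroxy-4-methoxy-7-methyl-6,8-dioxo-7,8-dihydro-6H-isochromen-7-yl butanoate | CCCC(=O)OC1(C)C(=O)C2=COC(CCCO[Si](C)(C)C(C)(C)C)=C(OC)C2=C(O)C1=O
F2 | step 5 | 2-methoxy-2-(phenylsulfonyl)acetic acid | COC(C(O)=O)S(=O)(=O)c1ccccc1
F3 | step 5 | [4-(allyloxy)-3,3-dimethoxy-5-methyl-6-oxocyclohexa-1,4-dien-1-yl]methyl 2-methoxy-2-(phenylsulfonyl)acetate | COC(C(=O)OCC1=CC(OC)(OC)C(OCC=C)=C(C)C1=O)S(=O)(=O)c1ccccc1
F4 | step 5 | 6-(allyloxy)-8-hydroxy-4,5-dimethoxy-7-methyl-4-(phenylsulfonyl)isochroman-3-one | COC1(S(=O)(=O)c3ccccc3)C(=O)OCc2c(O)c(C)c(OCC=C)c(OC)c12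
F5 | step 3 | 4-(allyloxy)-5-bromo-2-hydroxy-3-methylbenzaldehyde | O=Cc1cc(Br)c(OCC=C)c(C)c1O
F6 | step 3 | 4-(allyloxy)-2-hydroxy-5-methoxy-3-methylbenzaldehyde | O=Cc1cc(OC)c(OCC=C)c(C)c1O
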